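The 8,2'-biaryl bond is flanked on ring A by C8a, which carries O1 of ring C, and on ring E by C1', which carries C2 of ring F. The plan therefore ties the ring A phenol to the ring E carboxyl as an aryl ester and forges the biaryl bond by intramolecular Pd-catalysed C–H arylation, which in one operation gives a six-membered biaryl lactone with the linkage regiochemically fixed. The precursor is the 2-bromo-4-methoxybenzoate of a dibenzylated phloroacetophenone. The bridge is then reused: a ketone enolate opens the lactone, so its carbonyl becomes C2 of ring F and its oxygen O1 of ring C; both pyranones follow.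

Key step: step 3

Ring labels: rings A (benzo), C (pyranone) and B (4-methoxyphenyl) belong to the flavone that carries the 4-methoxyphenyl group; rings D (benzo), F (pyranone) and E (methoxyphenylene) belong to the other flavone.

Assumption: the tri-ortho-substituted biaryl axis is drawn without configuration, so the target is taken as configurationally undefined and no axial control is attempted; there is no stereocentre.

Step 1
Reactants: 1 2,4,6-trihydroxyacetophenone
Product: 2 1-[2,4-bis(benzyloxy)-6-hydroxyphenyl]ethan-1-one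
Conditions: BnBr (2.05 equiv), K2CO3 (2.1 equiv), DMF, rt
Reagents that add atoms: benzyl bromide, BrCc1ccccc1
Why: Williamson etherification stops at the dibenzyl stage because the last phenol is chelated to the acetyl carbonyl and is much less nucleophilic.

Step 2
Reactants: 3 2-bromo-4-methoxybenzoic acid; 2 1-[2,4-bis(benzyloxy)-6-hydroxyphenyl]ethan-1-one
Product: 5 2-acetyl-3,5-bis(benzyloxy)phenyl 2-bromo-4-methoxybenzoate, via 2-bromo-4-methoxybenzoyl chloride 4 (not isolated)
Conditions: 3, (COCl)2, cat. DMF, CH2Cl2, 0 °C to rt, evaporate; then 2, pyridine, cat. DMAP, CH2Cl2, 0 °C to rt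
Reagents that add atoms: none
Why: Acid chloride formation followed by DMAP-catalysed O-acylation of the phenol (nucleophilic acyl substitution) under an amine base too weak to enolise the acetyl group, so the ester should be isolable without Baker–Venkataraman migration.

Step 3
Reactants: 5 2-acetyl-3,5-bis(benzyloxy)phenyl 2-bromo-4-methoxybenzoate
Product: 6 4-acetyl-1,3-bis(benzyloxy)-9-methoxy-6H-benzo[c]chromen-6-one
Conditions: Pd(OAc)2 (10 mol %), PPh3 (20 mol %), NaOAc (2 equiv), N,N-dimethylacetamide, 120 °C, argon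
Reagents that add atoms: none
Why: Zerovalent palladium formed from Pd(OAc)2 and PPh3 inserts into the C–Br bond of ring E, acetate-assisted concerted metalation–deprotonation at the free position ortho to the ester oxygen of ring A gives a seven-membered diaryl palladacycle of divalent palladium, and reductive elimination forms the biaryl bond. The closest known reaction type is the Pd-catalysed intramolecular direct arylation of phenyl 2-halobenzoates to 6H-benzo[c]chromen-6-ones. The six-membered lactone ring is closed through its biaryl C–C bond, by ring contraction of the palladacycle on reductive elimination. No stereocentre is formed and the lactone-bridged axis is configurationally labile. The step needs regioselectivity, which the ester tether secures: the aryl–palladium unit can reach only the two positions ortho to the bridging oxygen, one of which carries the acetyl group, so only the future C8 of ring A reacts, and the methoxy position on ring E is fixed by the substitution of 3. It also needs chemoselectivity against acyl migration, which the weak carboxylate base should secure, since NaOAc serves the palladation but should not enolise the acetyl group.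

Step 4
Reactants: 6 4-acetyl-1,3-bis(benzyloxy)-9-methoxy-6H-benzo[c]chromen-6-one; 2 1-[2,4-bis(benzyloxy)-6-hydroxyphenyl]ethan-1-one
Product: 8 1-[2-(3-acetyl-4,6-bis(benzyloxy)-2-hydroxyphenyl)-4-methoxyphenyl]-3-[2,4-bis(benzyloxy)-6-hydroxyphenyl]propane-1,3-dione, via dilithium phenoxide enolate 7 (not isolated)
Conditions: 2 (2.5 equiv), LiN(SiMe3)2 (5.0 equiv), THF, −78 to −10 °C; then 6 in THF added slowly at −78 °C, warm to 0 °C; 1 M HCl quench; excess 2 recovered
Reagents that add atoms: none
Why: Proposed new method: the enolate carbon of 7 should add to the strained aryl lactone carbonyl of 6, the tetrahedral intermediate should expel the ring A 2-acylphenoxide, and a second equivalent of 7 should deprotonate the new 1,3-diketone and make the opening irreversible; the closest known reaction types are the Claisen-type acylation of 2-hydroxyacetophenone dianions generated with LiN(SiMe3)2 by aroyl chlorides and esters, and the ring opening of benzo[c]chromen-6-one biaryl lactones by O-, N- and H-nucleophiles; slow inverse addition into excess dianion with no free amide base is meant to suppress enolisation and self-condensation through the acetyl group of 6.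

Step 5
Reactants: 8 1-[2-(3-acetyl-4,6-bis(benzyloxy)-2-hydroxyphenyl)-4-methoxyphenyl]-3-[2,4-bis(benzyloxy)-6-hydroxyphenyl]propane-1,3-dione
Product: 9 2-[2-(3-acetyl-4,6-bis(benzyloxy)-2-hydroxyphenyl)-4-methoxyphenyl]-5,7-bis(benzyloxy)-4H-chromen-4-one
Conditions: cat. H2SO4, AcOH, 60 °C
Reagents that add atoms: none
Why: Acid-catalysed cyclodehydration of a 1-(2-hydroxyaryl)-1,3-diketone closes pyranone ring F through the ring D phenol, and the competing hemiketal with the ring A phenol is reversible under acid and should drain to the conjugated chromone.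

Step 6
Reactants: 9 2-[2-(3-acetyl-4,6-bis(benzyloxy)-2-hydroxyphenyl)-4-methoxyphenyl]-5,7-bis(benzyloxy)-4H-chromen-4-one; 10 4-methoxybenzaldehyde
Product: 11 (E)-1-[4,6-bis(benzyloxy)-3-{2-[5,7-bis(benzyloxy)-4-oxo-4H-chromen-2-yl]-5-methoxyphenyl}-2-hydroxyphenyl]-3-(4-methoxyphenyl)prop-2-en-1-one
Conditions: KOH (50% aq.), EtOH/THF, rt
Reagents that add atoms: none
Why: Claisen–Schmidt condensation of the methyl ketone with a non-enolisable aldehyde, the dehydration giving the thermodynamically favoured E enone, with the ring A phenoxide shielding the ketone from other base chemistry.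

Step 7
Reactants: 11 (E)-1-[4,6-bis(benzyloxy)-3-{2-[5,7-bis(benzyloxy)-4-oxo-4H-chromen-2-yl]-5-methoxyphenyl}-2-hydroxyphenyl]-3-(4-methoxyphenyl)prop-2-en-1-one
Product: 12 5,7-bis(benzyloxy)-8-{2-[5,7-bis(benzyloxy)-4-oxo-4H-chromen-2-yl]-5-methoxyphenyl}-2-(4-methoxyphenyl)-4H-chromen-4-one
Conditions: I2 (10 mol %), DMSO, 130 °C
Reagents that add atoms: none
Why: Iodine-catalysed oxidative cyclisation of a 2'-hydroxychalcone (oxa-Michael closure of ring C, then iodination and loss of HI, which DMSO reoxidises) should give the flavone, and any partial loss of the benzyl ether peri to the carbonyl is harmless because step 8 removes all four.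

Step 8
Reactants: 12 5,7-bis(benzyloxy)-8-{2-[5,7-bis(benzyloxy)-4-oxo-4H-chromen-2-yl]-5-methoxyphenyl}-2-(4-methoxyphenyl)-4H-chromen-4-one
Product: 13 5,7-dihydroxy-8-[2-(5,7-dihydroxy-4-oxo-4H-chromen-2-yl)-5-methoxyphenyl]-2-(4-methoxyphenyl)-4H-chromen-4-one (CNP0394081.0)
Conditions: H2 (1 atm), 10% Pd/C, THF/MeOH, rt
Reagents that add atoms: none
Why: Catalytic hydrogenolysis cleaves the four benzylic C–O bonds while the two aryl methyl ethers are inert and the aryl-conjugated pyranone double bonds should be reduced far more slowly.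

Compound list
1 | 2,4,6-trihydroxyacetophenone | CC(=O)c1c(O)cc(O)cc1O | starting material
2 | 1-[2,4-bis(benzyloxy)-6-hydroxyphenyl]ethan-1-one | CC(=O)c1c(O)cc(OCc2ccccc2)cc1OCc1ccccc1 | intermediate
3 | 2-bromo-4-methoxybenzoic acid | COc1ccc(C(=O)O)c(Br)c1 | starting material
4 | 2-bromo-4-methoxybenzoyl chloride | COc1ccc(C(=O)Cl)c(Br)c1 | intermediate
5 | 2-acetyl-3,5-bis(benzyloxy)phenyl 2-bromo-4-methoxybenzoate | CC(=O)c1c(OC(=O)c2ccc(OC)cc2Br)cc(OCc2ccccc2)cc1OCc1ccccc1 | intermediate
6 | 4-acetyl-1,3-bis(benzyloxy)-9-methoxy-6H-benzo[c]chromen-6-one | CC(=O)c1c2OC(=O)c3ccc(OC)cc3-c2c(OCc2ccccc2)cc1OCc1ccccc1 | intermediate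
7 | dilithium phenoxide enolate of 2 | [Li+].[Li+].C=C([O-])c1c([O-])cc(OCc2ccccc2)cc1OCc1ccccc1 | intermediate
8 | 1-[2-(3-acetyl-4,6-bis(benzyloxy)-2-hydroxyphenyl)-4-methoxyphenyl]-3-[2,4-bis(benzyloxy)-6-hydroxyphenyl]propane-1,3-dione | CC(=O)c1c(O)c(-c2cc(OC)ccc2C(=O)CC(=O)c2c(O)cc(OCc3ccccc3)cc2OCc2ccccc2)c(OCc2ccccc2)cc1OCc1ccccc1 | intermediate
9 | 2-[2-(3-acetyl-4,6-bis(benzyloxy)-2-hydroxyphenyl)-4-methoxyphenyl]-5,7-bis(benzyloxy)-4H-chromen-4-one | CC(=O)c1c(O)c(-c2cc(OC)ccc2-c2cc(=O)c3c(OCc4ccccc4)cc(OCc4ccccc4)cc3o2)c(OCc2ccccc2)cc1OCc1ccccc1 | intermediate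
10 | 4-methoxybenzaldehyde | COc1ccc(C=O)cc1 | starting material
11 | (E)-1-[4,6-bis(benzyloxy)-3-{2-[5,7-bis(benzyloxy)-4-oxo-4H-chromen-2-yl]-5-methoxyphenyl}-2-hydroxyphenyl]-3-(4-methoxyphenyl)prop-2-en-1-one | COc1ccc(/C=C/C(=O)c2c(O)c(-c3cc(OC)ccc3-c3cc(=O)c4c(OCc5ccccc5)cc(OCc5ccccc5)cc4o3)c(OCc3ccccc3)cc2OCc2ccccc2)cc1 | intermediate
12 | 5,7-bis(benzyloxy)-8-{2-[5,7-bis(benzyloxy)-4-oxo-4H-chromen-2-yl]-5-methoxyphenyl}-2-(4-methoxyphenyl)-4H-chromen-4-one | COc1ccc(-c2cc(=O)c3c(OCc4ccccc4)cc(OCc4ccccc4)c(-c4cc(OC)ccc4-c4cc(=O)c5c(OCc6ccccc6)cc(OCc6ccccc6)cc5o4)c3o2)cc1 | intermediate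
13 | 5,7-dihydroxy-8-[2-(5,7-dihydroxy-4-oxo-4H-chromen-2-yl)-5-methoxyphenyl]-2-(4-methoxyphenyl)-4H-chromen-4-one (CNP0394081.0) | COc1ccc(-c2cc(=O)c3c(O)cc(O)c(-c4cc(OC)ccc4-c4cc(=O)c5c(O)cc(O)cc5o4)c3o2)cc1 | target

Total step count: 8. Longest linear sequence: 8 steps (1 to 13 through 2, 5, 6, 8, 9, 11 and 12).

Steps most likely to fail

Step 4. The acetyl group of the lactone may transfer a proton to the dianion and then self-condense, or the enolate may add to the ketone instead of acylating at the lactone carbonyl. The fallback uses only known reactions, sets out from 6 and returns at 9. The lactone is saponified (KOH, aqueous THF) and the dried dipotassium phenoxide carboxylate is alkylated on both oxygens with MOMCl in DMF to give methoxymethyl 2-[3-acetyl-4,6-bis(benzyloxy)-2-(methoxymethoxy)phenyl]-4-methoxybenzoate F1. LiOH in aqueous THF then cleaves only the acetal ester to 2-[3-acetyl-4,6-bis(benzyloxy)-2-(methoxymethoxy)phenyl]-4-methoxybenzoic acid F2, which cannot relactonise because the ring A oxygen is capped. Steglich esterification with 2 (EDC·HCl, DMAP, CH2Cl2) should give 2-acetyl-3,5-bis(benzyloxy)phenyl 2-[3-acetyl-4,6-bis(benzyloxy)-2-(methoxymethoxy)phenyl]-4-methoxybenzoate F3. Baker–Venkataraman rearrangement (powdered KOH, pyridine, 50 °C; six-membered acyl transfer to the ring D acetyl is favoured over the eight-membered alternative) should give 1-[2-(3-acetyl-4,6-bis(benzyloxy)-2-(methoxymethoxy)phenyl)-4-methoxyphenyl]-3-[2,4-bis(benzyloxy)-6-hydroxyphenyl]propane-1,3-dione F4. Catalytic H2SO4 in AcOH then closes ring F and removes the acetal in the same operation, giving 9.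

Step 3. At 120 °C with carboxylate base the ester may undergo acyl migration to the acetyl methyl group or cleavage before palladation, and oxidative addition may end in hydrodebromination because the C–H position lies between two oxygen substituents. The fallback replaces the C–H arylation by a cross-coupling, sets out from 2 and 3 and returns at 6. Iodination of 2 with benzyltrimethylammonium dichloroiodate (CaCO3, CH2Cl2/MeOH) ortho to the free phenol should give 1-[4,6-bis(benzyloxy)-2-hydroxy-3-iodophenyl]ethan-1-one F5. Acid 3 is esterified (MeOH, cat. H2SO4) to methyl 2-bromo-4-methoxybenzoate F6 and borylated (B2pin2, PdCl2(dppf), KOAc, dioxane, 90 °C) to methyl 4-methoxy-2-(4,4,5,5-tetramethyl-1,3,2-dioxaborolan-2-yl)benzoate F7. Suzuki–Miyaura coupling of F5 with F7 (Pd(OAc)2, SPhos, K3PO4, toluene/water, 90 °C) should give methyl 2-[3-acetyl-4,6-bis(benzyloxy)-2-hydroxyphenyl]-4-methoxybenzoate F8, which is expected to lactonise in the flask, or on brief TsOH treatment, to 6.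

Step 6. Hydroxide may open pyranone ring F by conjugate addition during the long exposure that the hindered, fully flanked ketone needs, and the condensation itself may stall. The fallback builds ring C by acyl transfer instead of aldol chemistry, sets out from 9 and returns at 12, bypassing 11. Acylation of the ring A phenol with 4-methoxybenzoyl chloride (pyridine, DMAP) should give 2-acetyl-3,5-bis(benzyloxy)-6-{2-[5,7-bis(benzyloxy)-4-oxo-4H-chromen-2-yl]-5-methoxyphenyl}phenyl 4-methoxybenzoate F9. Baker–Venkataraman rearrangement with the non-nucleophilic base LiN(SiMe3)2 (THF, −78 °C to rt) should give 1-[4,6-bis(benzyloxy)-3-{2-[5,7-bis(benzyloxy)-4-oxo-4H-chromen-2-yl]-5-methoxyphenyl}-2-hydroxyphenyl]-3-(4-methoxyphenyl)propane-1,3-dione F10. Catalytic H2SO4 in AcOH then closes ring C to give 12.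

Further compounds
F1 | step 4 | methoxymethyl 2-[3-acetyl-4,6-bis(benzyloxy)-2-(methoxymethoxy)phenyl]-4-methoxybenzoate | CC(=O)c1c(OCOC)c(-c2cc(OC)ccc2C(=O)OCOC)c(OCc2ccccc2)cc1OCc1ccccc1
F2 | step 4 | 2-[3-acetyl-4,6-bis(benzyloxy)-2-(methoxymethoxy)phenyl]-4-methoxybenzoic acid | CC(=O)c1c(OCOC)c(-c2cc(OC)ccc2C(=O)O)c(OCc2ccccc2)cc1OCc1ccccc1
F3 | step 4 | 2-acetyl-3,5-bis(benzyloxy)phenyl 2-[3-acetyl-4,6-bis(benzyloxy)-2-(methoxymethoxy)phenyl]-4-methoxybenzoate | CC(=O)c1c(OCOC)c(-c2cc(OC)ccc2C(=O)Oc2cc(OCc3ccccc3)cc(OCc3ccccc3)c2C(C)=O)c(OCc2ccccc2)cc1OCc1ccccc1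
F4 | step 4 | 1-[2-(3-acetyl-4,6-bis(benzyloxy)-2-(methoxymethoxy)phenyl)-4-methoxyphenyl]-3-[2,4-bis(benzyloxy)-6-hydroxyphenyl]propane-1,3-dione | CC(=O)c1c(OCOC)c(-c2cc(OC)ccc2C(=O)CC(=O)c2c(O)cc(OCc3ccccc3)cc2OCc2ccccc2)c(OCc2ccccc2)cc1OCc1ccccc1
F5 | step 3 | 1-[4,6-bis(benzyloxy)-2-hydroxy-3-iodophenyl]ethan-1-one | CC(=O)c1c(O)c(I)c(OCc2ccccc2)cc1OCc1ccccc1
F6 | step 3 | methyl 2-bromo-4-methoxybenzoate | COC(=O)c1ccc(OC)cc1Br
F7 | step 3 | methyl 4-methoxy-2-(4,4,5,5-tetramethyl-1,3,2-dioxaborolan-2-yl)benzoate | COC(=O)c1ccc(OC)cc1B1OC(C)(C)C(C)(C)O1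
F8 | step 3 | methyl 2-[3-acetyl-4,6-bis(benzyloxy)-2-hydroxyphenyl]-4-methoxybenzoate | CC(=O)c1c(O)c(-c2cc(OC)ccc2C(=O)OC)c(OCc2ccccc2)cc1OCc1ccccc1
F9 | step 6 | 2-acetyl-3,5-bis(benzyloxy)-6-{2-[5,7-bis(benzyloxy)-4-oxo-4H-chromen-2-yl]-5-methoxyphenyl}phenyl 4-methoxybenzoate | CC(=O)c1c(OC(=O)c2ccc(OC)cc2)c(-c2cc(OC)ccc2-c2cc(=O)c3c(OCc4ccccc4)cc(OCc4ccccc4)cc3o2)c(OCc2ccccc2)cc1OCc1ccccc1
F10 | step 6 | 1-[4,6-bis(benzyloxy)-3-{2-[5,7-bis(benzyloxy)-4-oxo-4H-chromen-2-yl]-5-methoxyphenyl}-2-hydroxyphenyl]-3-(4-methoxyphenyl)propane-1,3-dione | COc1ccc(C(=O)CC(=O)c2c(O)c(-c3cc(OC)ccc3-c3cc(=O)c4c(OCc5ccccc5)cc(OCc5ccccc5)cc4o3)c(OCc3ccccc3)cc2OCc2ccccc2)cc1
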